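**Retrosynthetic overview**

1. Laxiflorin comes from its tetrakis(tert-butyldimethylsilyl) ether by buffered fluoride; nothing else changes after the key step.
2. The key disconnection is C2–C3 of ring C. C2 is benzylic to ring B and bonded to O1, so in the O1 (4-silyloxy-3-methoxybenzyl) ether of a ring A aryl diazomethyl ketone (carbene carbon = C3, on the C4 acyl group at C4a) its C–H bonds are doubly activated toward carbene insertion.
3. The diazoketone comes from the C4a carboxylic acid, and that from the C4a aldehyde; the O1–CH2 bond is made by a Mitsunobu reaction with silylated vanillyl alcohol (from vanillin).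
4. The hexasubstituted ring A comes from 2,6-dihydroxybenzaldehyde: the CHO becomes the C6 hydroxyethyl chain between O5 and O7, O1 enters para to it by C–H borylation/oxidation, the C8 prenyl group by O-(1,1-dimethylallyl)ation/Claisen rearrangement, and the C4a formyl group by magnesium-mediated ortho-formylation.
5. Ring order: rings A and B are bought as arenes; ring C is the only ring made, in the key step.

Key step: step 15

Remarks and assumptions:
- TBS = tert-butyldimethylsilyl. Flavanone numbering (O1, C2, C3, C4, C4a, C5–C8, C8a; rings A, B, C) is used for the ring A intermediates as well.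
- The enantiomer of Rh2(PTTL)4 that favours the pro-S benzylic hydrogen of this diazoketone is meant. Either enantiomer comes from the corresponding tert-leucine, and the first run shows the sense of induction.

**Route**

Step 1
Reactants: 1 vanillin
Product: 2 4-(TBSO)-3-methoxybenzaldehyde
Conditions: TBSCl, imidazole, DMF, rt
Reagents that add atoms: tert-butyldimethylsilyl chloride, CC(C)(C)[Si](C)(C)Cl
Why: Imidazole-promoted silylation of the single phenol gives the aryl silyl ether and leaves the aldehyde untouched (silyl ether formation).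

Step 2
Reactants: 2 4-(TBSO)-3-methoxybenzaldehyde
Product: 3 [4-(TBSO)-3-methoxyphenyl]methanol
Conditions: NaBH4, MeOH/THF, 0 °C
Reagents that add atoms: none
Why: Borohydride reduction of the aryl aldehyde to the benzylic alcohol is fast at 0 °C, so the aryl silyl ether should survive the short contact with methanol.

Step 3
Reactants: 4 2-methylbut-3-en-2-ol
Product: 5 tert-butyl 2-methylbut-3-en-2-yl carbonate
Conditions: n-BuLi, THF, −78 °C; Boc2O, −78 °C → rt
Reagents that add atoms: di-tert-butyl dicarbonate, CC(C)(C)OC(=O)OC(=O)OC(C)(C)C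
Why: The lithium alkoxide of the tertiary allylic alcohol attacks a carbonyl of di-tert-butyl dicarbonate to give the mixed carbonate (alkoxide acylation), which serves as the ionisable leaving group of step 9.

Step 4
Reactants: 6 2,6-dihydroxybenzaldehyde
Product: 7 2,6-bis(TBSO)benzaldehyde
Conditions: TBSCl, imidazole, DMAP (cat.), DMF, rt → 40 °C
Reagents that add atoms: tert-butyldimethylsilyl chloride, CC(C)(C)[Si](C)(C)Cl
Why: Both hydrogen-bonded phenols are silylated under imidazole/DMF conditions (silyl ether formation), giving the bulky silyl ethers that later flank C6 as O5 and O7 and carry no C–H bond next to oxygen.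

Step 5
Reactants: 7 2,6-bis(TBSO)benzaldehyde
Product: 8 1,3-bis(TBSO)-2-vinylbenzene
Conditions: Ph3PCH3Br, KN(SiMe3)2, THF, 0 °C → rt
Reagents that add atoms: methyltriphenylphosphonium bromide, C[P+](c1ccccc1)(c1ccccc1)c1ccccc1.[Br-]
Why: Wittig methylenation with the unstabilised ylide converts even a doubly ortho-substituted aryl aldehyde into the styrene and does not touch the silyl ethers.

Step 6
Reactants: 8 1,3-bis(TBSO)-2-vinylbenzene
Product: 10 2-[2,6-bis(TBSO)phenyl]ethanol, via alkylborane 9 (not isolated)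
Conditions: 9-BBN, THF, 0 °C → 50 °C; then aq. NaOAc, 30% H2O2, 0 °C → rt
Reagents that add atoms: 9-borabicyclo[3.3.1]nonane, B1C2CCCC1CCC2 (boron and bicyclic carbons of intermediate 9 only); hydrogen peroxide, OO (hydroxyl oxygen of 10)
Why: 9-BBN adds boron to the terminal carbon of the styrene (anti-Markovnikov hydroboration) and acetate-buffered peroxide oxidation replaces boron by hydroxyl without the hydroxide that would cleave aryl silyl ethers.

Step 7
Reactants: 10 2-[2,6-bis(TBSO)phenyl]ethanol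
Product: 11 1,3-bis(TBSO)-2-[2-(TBSO)ethyl]benzene
Conditions: TBSCl, imidazole, CH2Cl2, rt
Reagents that add atoms: tert-butyldimethylsilyl chloride, CC(C)(C)[Si](C)(C)Cl
Why: Silylation of the primary alcohol (silyl ether formation) masks the only O–H bond, which would otherwise consume boron reagent in step 8 and capture the carbene in step 15.

Step 8
Reactants: 11 1,3-bis(TBSO)-2-[2-(TBSO)ethyl]benzene
Product: 13 3,5-bis(TBSO)-4-[2-(TBSO)ethyl]phenol, via aryl pinacol boronate 12 (not isolated)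
Conditions: [Ir(OMe)(cod)]2 (1.5 mol %), 4,4′-di-tert-butyl-2,2′-bipyridine (3 mol %), B2pin2, hexane, 80 °C; then KHSO5 (as 2KHSO5·KHSO4·K2SO4), acetone/H2O, rt, 10 min
Reagents that add atoms: bis(pinacolato)diboron, CC1(C)OB(OC1(C)C)B1OC(C)(C)C(C)(C)O1 (boryl group of intermediate 12 only); potassium peroxymonosulfate, [K+].[O-]S(=O)(=O)OO (phenol oxygen of 13)
Why: Iridium-catalysed aromatic C–H borylation is governed by sterics and takes the only ring C–H that has no ortho substituent, para to the side chain, and peroxymonosulfate then replaces boron by hydroxyl (ipso-hydroxylation), so the future O1 is introduced already distinguished from the silylated O5 and O7.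

Step 9
Reactants: 13 3,5-bis(TBSO)-4-[2-(TBSO)ethyl]phenol; 5 tert-butyl 2-methylbut-3-en-2-yl carbonate
Product: 14 1,3-bis(TBSO)-2-[2-(TBSO)ethyl]-5-(2-methylbut-3-en-2-yloxy)benzene
Conditions: Pd(PPh3)4 (3 mol %), THF, 4 Å MS, 0 °C
Reagents that add atoms: none
Why: Ionisation of carbonate 5 by zerovalent palladium gives a 1,1-dimethyl-π-allyl complex that the phenoxide attacks kinetically at the more substituted terminus (Tsuji–Trost O-allylation), giving the tertiary aryl ether.

Step 10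
Reactants: 14 1,3-bis(TBSO)-2-[2-(TBSO)ethyl]-5-(2-methylbut-3-en-2-yloxy)benzene
Product: 15 2-(3-methylbut-2-en-1-yl)-3,5-bis(TBSO)-4-[2-(TBSO)ethyl]phenol
Conditions: PhMe, PhNEt2 (0.2 equiv), 110 °C
Reagents that add atoms: none
Why: Aromatic Claisen rearrangement ([3,3]-sigmatropic shift) transfers the allyl unit with transposition to one of the two equivalent ortho carbons and rearomatises to the phenol, so the prenyl group ends at C8 next to the free O1 hydroxyl, the para carbon being blocked by the side chain.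

Step 11
Reactants: 15 2-(3-methylbut-2-en-1-yl)-3,5-bis(TBSO)-4-[2-(TBSO)ethyl]phenol
Product: 16 2-hydroxy-3-(3-methylbut-2-en-1-yl)-4,6-bis(TBSO)-5-[2-(TBSO)ethyl]benzaldehyde
Conditions: MgCl2, Et3N, (CH2O)n, THF, reflux; then aq. citric acid
Reagents that add atoms: formaldehyde (as paraformaldehyde), C=O
Why: In the magnesium phenoxide the metal delivers formaldehyde to the ortho carbon and a second formaldehyde oxidises the hydroxymethyl intermediate (Casnati–Skattebøl ortho-formylation), and the only free ring carbon is C4a.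

Step 12
Reactants: 16 2-hydroxy-3-(3-methylbut-2-en-1-yl)-4,6-bis(TBSO)-5-[2-(TBSO)ethyl]benzaldehyde; 3 [4-(TBSO)-3-methoxyphenyl]methanol
Product: 17 2-{[4-(TBSO)-3-methoxyphenyl]methoxy}-3-(3-methylbut-2-en-1-yl)-4,6-bis(TBSO)-5-[2-(TBSO)ethyl]benzaldehyde
Conditions: PPh3, DIAD, THF, 0 °C → rt
Reagents that add atoms: none
Why: The chelated, acidic salicylaldehyde hydroxyl is alkylated by the benzylic alcohol under Mitsunobu conditions (SN2 displacement of the oxyphosphonium ion), which avoids carbonate bases that would strip aryl silyl ethers and avoids the labile 4-silyloxybenzyl bromide.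

Step 13
Reactants: 17 2-{[4-(TBSO)-3-methoxyphenyl]methoxy}-3-(3-methylbut-2-en-1-yl)-4,6-bis(TBSO)-5-[2-(TBSO)ethyl]benzaldehyde
Product: 18 2-{[4-(TBSO)-3-methoxyphenyl]methoxy}-3-(3-methylbut-2-en-1-yl)-4,6-bis(TBSO)-5-[2-(TBSO)ethyl]benzoic acid
Conditions: NaClO2, NaH2PO4, 2-methyl-2-butene (large excess), t-BuOH/THF/H2O, 0 °C → rt
Reagents that add atoms: sodium chlorite, [Na+].[O-]Cl=O
Why: Pinnick oxidation converts the hindered aryl aldehyde into the acid at about pH 4, and the large excess of 2-methyl-2-butene takes up hypochlorous acid before it can reach the prenyl alkene or ring B.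

Step 14
Reactants: 18 2-{[4-(TBSO)-3-methoxyphenyl]methoxy}-3-(3-methylbut-2-en-1-yl)-4,6-bis(TBSO)-5-[2-(TBSO)ethyl]benzoic acid
Product: 20 2-diazo-1-{2-{[4-(TBSO)-3-methoxyphenyl]methoxy}-3-(3-methylbut-2-en-1-yl)-4,6-bis(TBSO)-5-[2-(TBSO)ethyl]phenyl}ethanone, via acid chloride 19 (not isolated)
Conditions: Me2C=C(Cl)NMe2, CH2Cl2, 0 °C → rt; then CH2N2 (excess), Et2O, 0 °C
Reagents that add atoms: 1-chloro-N,N,2-trimethylprop-1-en-1-amine, CC(C)=C(Cl)N(C)C (chlorine of intermediate 19 only); diazomethane, C=[N+]=[N-] (diazomethyl carbon and nitrogens of 20)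
Why: The α-chloroenamine makes the acid chloride under neutral conditions, so the acid-labile benzyl ether and silyl ethers are kept, and diazomethane is then C-acylated to the diazoketone while a second equivalent removes HCl as chloromethane (first stage of the Arndt–Eistert sequence).

Step 15
Reactants: 20 2-diazo-1-{2-{[4-(TBSO)-3-methoxyphenyl]methoxy}-3-(3-methylbut-2-en-1-yl)-4,6-bis(TBSO)-5-[2-(TBSO)ethyl]phenyl}ethanone
Product: 21 (2S)-5,7-bis(TBSO)-6-[2-(TBSO)ethyl]-2-[4-(TBSO)-3-methoxyphenyl]-8-(3-methylbut-2-en-1-yl)chroman-4-one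
Conditions: dirhodium tetrakis(N-phthaloyl-tert-leucinate), Rh2(PTTL)4 (2 mol %, antipode chosen for the 2S product), CH2Cl2, 4 Å MS, slow addition of 20 by syringe pump, 0 °C → rt
Reagents that add atoms: none
Why: The dirhodium tetracarboxylate (divalent rhodium) takes up the diazo carbon of 20, N2 leaves, and the electrophilic rhodium carbene at the future C3 inserts into a benzylic C–H bond of the O1–CH2–aryl group through a three-centre, hydride-transfer-like transition state in which the C2–C3 bond forms with retention at C2. The closest known reaction type is the chiral dirhodium carboxylate-catalysed intramolecular C–H insertion of 2-alkoxyaryl diazoketones to 2-substituted chroman-4-ones. Ring C closes as a six-membered ring by 1,6-insertion along the chain C3–C4–C4a–C8a–O1–C2, the usual five-membered mode being closed because the atom at that distance is O1. C2 is set by the catalyst: the N-phthaloyl-tert-leucinate ligands differentiate the two enantiotopic benzylic hydrogens, and replacement of the pro-S hydrogen with retention gives 2S. The step needs C–H insertion to outrun oxonium ylide formation at O1 (which would end in a [1,2]-benzyl shift to a coumaranone), attack on the O5 silyl ether oxygen and bimolecular reaction with the prenyl alkene; the substrate secures this because the C–H bond is activated by both O1 and the para-silyloxy ring B, O1 is hindered between the prenyl and acyl groups, O5 carries a bulky silyl group with no C–H bond next to oxygen, the C6 and C8 side chains sit meta to the acyl carbon and cannot reach the carbene, and slow addition keeps the diazoketone dilute.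

Step 16
Reactants: 21 (2S)-5,7-bis(TBSO)-6-[2-(TBSO)ethyl]-2-[4-(TBSO)-3-methoxyphenyl]-8-(3-methylbut-2-en-1-yl)chroman-4-one
Product: 22 laxiflorin, (2S)-5,7-dihydroxy-2-(4-hydroxy-3-methoxyphenyl)-6-(2-hydroxyethyl)-8-(3-methylbut-2-en-1-yl)chroman-4-one
Conditions: Bu4NF, AcOH (1:1.2), THF, 0 °C → rt
Reagents that add atoms: none
Why: Fluoride cleaves all four Si–O bonds (silyl ether cleavage) while acetic acid protonates each phenoxide as it forms, so neither retro-oxa-Michael opening of ring C nor quinone methide formation can scramble C2, and the prenyl group is not exposed to strong acid.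

**Compound list**

1 | vanillin | COc1cc(C=O)ccc1O | starting material
2 | 4-(tert-butyldimethylsilyloxy)-3-methoxybenzaldehyde | COc1cc(C=O)ccc1O[Si](C)(C)C(C)(C)C | intermediate
3 | [4-(tert-butyldimethylsilyloxy)-3-methoxyphenyl]methanol | COc1cc(CO)ccc1O[Si](C)(C)C(C)(C)C | intermediate
4 | 2-methylbut-3-en-2-ol | C=CC(C)(C)O | starting material
5 | tert-butyl 2-methylbut-3-en-2-yl carbonate | C=CC(C)(C)OC(=O)OC(C)(C)C | intermediate
6 | 2,6-dihydroxybenzaldehyde | O=Cc1c(O)cccc1O | starting material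
7 | 2,6-bis(tert-butyldimethylsilyloxy)benzaldehyde | O=Cc1c(O[Si](C)(C)C(C)(C)C)cccc1O[Si](C)(C)C(C)(C)C | intermediate
8 | 1,3-bis(tert-butyldimethylsilyloxy)-2-vinylbenzene | C=Cc1c(O[Si](C)(C)C(C)(C)C)cccc1O[Si](C)(C)C(C)(C)C | intermediate
9 | 9-{2-[2,6-bis(tert-butyldimethylsilyloxy)phenyl]ethyl}-9-borabicyclo[3.3.1]nonane (not isolated) | CC(C)(C)[Si](C)(C)Oc1cccc(O[Si](C)(C)C(C)(C)C)c1CCB1C2CCCC1CCC2 | intermediate
10 | 2-[2,6-bis(tert-butyldimethylsilyloxy)phenyl]ethanol | OCCc1c(O[Si](C)(C)C(C)(C)C)cccc1O[Si](C)(C)C(C)(C)C | intermediate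
11 | 1,3-bis(tert-butyldimethylsilyloxy)-2-[2-(tert-butyldimethylsilyloxy)ethyl]benzene | CC(C)(C)[Si](C)(C)OCCc1c(O[Si](C)(C)C(C)(C)C)cccc1O[Si](C)(C)C(C)(C)C | intermediate
12 | 2-{3,5-bis(tert-butyldimethylsilyloxy)-4-[2-(tert-butyldimethylsilyloxy)ethyl]phenyl}-4,4,5,5-tetramethyl-1,3,2-dioxaborolane (not isolated) | CC1(C)OB(OC1(C)C)c1cc(O[Si](C)(C)C(C)(C)C)c(CCO[Si](C)(C)C(C)(C)C)c(O[Si](C)(C)C(C)(C)C)c1 | intermediate
13 | 3,5-bis(tert-butyldimethylsilyloxy)-4-[2-(tert-butyldimethylsilyloxy)ethyl]phenol | Oc1cc(O[Si](C)(C)C(C)(C)C)c(CCO[Si](C)(C)C(C)(C)C)c(O[Si](C)(C)C(C)(C)C)c1 | intermediate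
14 | 1,3-bis(tert-butyldimethylsilyloxy)-2-[2-(tert-butyldimethylsilyloxy)ethyl]-5-(2-methylbut-3-en-2-yloxy)benzene | C=CC(C)(C)Oc1cc(O[Si](C)(C)C(C)(C)C)c(CCO[Si](C)(C)C(C)(C)C)c(O[Si](C)(C)C(C)(C)C)c1 | intermediate
15 | 2-(3-methylbut-2-en-1-yl)-3,5-bis(tert-butyldimethylsilyloxy)-4-[2-(tert-butyldimethylsilyloxy)ethyl]phenol | Oc1cc(O[Si](C)(C)C(C)(C)C)c(CCO[Si](C)(C)C(C)(C)C)c(O[Si](C)(C)C(C)(C)C)c1CC=C(C)C | intermediate
16 | 2-hydroxy-3-(3-methylbut-2-en-1-yl)-4,6-bis(tert-butyldimethylsilyloxy)-5-[2-(tert-butyldimethylsilyloxy)ethyl]benzaldehyde | O=Cc1c(O)c(CC=C(C)C)c(O[Si](C)(C)C(C)(C)C)c(CCO[Si](C)(C)C(C)(C)C)c1O[Si](C)(C)C(C)(C)C | intermediate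
17 | 2-{[4-(tert-butyldimethylsilyloxy)-3-methoxyphenyl]methoxy}-3-(3-methylbut-2-en-1-yl)-4,6-bis(tert-butyldimethylsilyloxy)-5-[2-(tert-butyldimethylsilyloxy)ethyl]benzaldehyde | O=Cc1c(OCc2ccc(O[Si](C)(C)C(C)(C)C)c(OC)c2)c(CC=C(C)C)c(O[Si](C)(C)C(C)(C)C)c(CCO[Si](C)(C)C(C)(C)C)c1O[Si](C)(C)C(C)(C)C | intermediate
18 | 2-{[4-(tert-butyldimethylsilyloxy)-3-methoxyphenyl]methoxy}-3-(3-methylbut-2-en-1-yl)-4,6-bis(tert-butyldimethylsilyloxy)-5-[2-(tert-butyldimethylsilyloxy)ethyl]benzoic acid | OC(=O)c1c(OCc2ccc(O[Si](C)(C)C(C)(C)C)c(OC)c2)c(CC=C(C)C)c(O[Si](C)(C)C(C)(C)C)c(CCO[Si](C)(C)C(C)(C)C)c1O[Si](C)(C)C(C)(C)C | intermediate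
19 | 2-{[4-(tert-butyldimethylsilyloxy)-3-methoxyphenyl]methoxy}-3-(3-methylbut-2-en-1-yl)-4,6-bis(tert-butyldimethylsilyloxy)-5-[2-(tert-butyldimethylsilyloxy)ethyl]benzoyl chloride (not isolated) | O=C(Cl)c1c(OCc2ccc(O[Si](C)(C)C(C)(C)C)c(OC)c2)c(CC=C(C)C)c(O[Si](C)(C)C(C)(C)C)c(CCO[Si](C)(C)C(C)(C)C)c1O[Si](C)(C)C(C)(C)C | intermediate
20 | 2-diazo-1-{2-{[4-(tert-butyldimethylsilyloxy)-3-methoxyphenyl]methoxy}-3-(3-methylbut-2-en-1-yl)-4,6-bis(tert-butyldimethylsilyloxy)-5-[2-(tert-butyldimethylsilyloxy)ethyl]phenyl}ethanone | [N-]=[N+]=CC(=O)c1c(OCc2ccc(O[Si](C)(C)C(C)(C)C)c(OC)c2)c(CC=C(C)C)c(O[Si](C)(C)C(C)(C)C)c(CCO[Si](C)(C)C(C)(C)C)c1O[Si](C)(C)C(C)(C)C | intermediate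
21 | (2S)-5,7-bis(tert-butyldimethylsilyloxy)-6-[2-(tert-butyldimethylsilyloxy)ethyl]-2-[4-(tert-butyldimethylsilyloxy)-3-methoxyphenyl]-8-(3-methylbut-2-en-1-yl)chroman-4-one | COc1cc([C@@H]2CC(=O)c3c(O[Si](C)(C)C(C)(C)C)c(CCO[Si](C)(C)C(C)(C)C)c(O[Si](C)(C)C(C)(C)C)c(CC=C(C)C)c3O2)ccc1O[Si](C)(C)C(C)(C)C | intermediate
22 | laxiflorin, (2S)-5,7-dihydroxy-2-(4-hydroxy-3-methoxyphenyl)-6-(2-hydroxyethyl)-8-(3-methylbut-2-en-1-yl)chroman-4-one | COc1cc([C@@H]2CC(=O)c3c(O)c(CCO)c(O)c(CC=C(C)C)c3O2)ccc1O | target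

**Step count**

Total: 16 steps. Longest linear sequence: 13 steps (steps 4–16, from 2,6-dihydroxybenzaldehyde 6 to laxiflorin 22).

**Steps most likely to fail**

1. Step 15. The carbene may be captured by the O1 lone pair (oxonium ylide formation followed by benzyl migration) faster than it inserts, or it may discriminate poorly between the two enantiotopic benzylic hydrogens. The fallback builds C2 by a known enantioselective conjugate arylation of a chromone instead; it sets out from 16 and comes back at 21. Aldehyde 16 with MeMgBr (2.2 equiv, THF, 0 °C) should give the benzylic alcohol 1-{2-hydroxy-3-prenyl-4,6-bis(TBSO)-5-[2-(TBSO)ethyl]phenyl}ethanol F1. MnO2 in CH2Cl2 would oxidise it to the 2-hydroxyacetophenone F2. Me2NCH(OMe)2 in toluene at 90 °C would give the enaminone F3, and pyridinium p-toluenesulfonate (or silica gel) would close it to the chromone 5,7-bis(TBSO)-6-[2-(TBSO)ethyl]-8-prenyl-4H-chromen-4-one F4. In parallel, commercial 4-bromo-2-methoxyphenol would be silylated (TBSCl, imidazole) to the aryl bromide F5 and converted with n-BuLi and B(OiPr)3, then aqueous work-up, into [4-(TBSO)-3-methoxyphenyl]boronic acid F6. Addition of F6 to F4 with Pd(OCOCF3)2, a chiral tert-butyl pyridine-oxazoline ligand (enantiomer chosen for 2S), NH4PF6 and H2O in ClCH2CH2Cl at 60 °C should then give 21.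

2. Step 14. Acylation of diazomethane at the doubly ortho-substituted acid chloride may be slow, with loss of the O5 silyl group or decomposition of the activated acid in the meantime. The fallback makes the diazo group by diazo transfer to a methyl ketone; it sets out from 17 and comes back at 20. Aldehyde 17 with MeMgBr (THF, −78 °C) should give the secondary benzylic alcohol F7. Dess–Martin periodinane (CH2Cl2, NaHCO3) would give the aryl methyl ketone F8. LiN(SiMe3)2 and then CF3CO2CH2CF3 (THF, −78 °C) would give the 4,4,4-trifluoro-1-arylbutane-1,3-dione F9. Methanesulfonyl azide, Et3N and H2O in MeCN should then give 20 by detrifluoroacetylative diazo transfer.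

3. Step 9. The phenoxide may attack the unsubstituted allyl terminus or react through a ring carbon, and palladium may isomerise the tertiary ether to the linear prenyl ether, which would not give the prenyl group on Claisen rearrangement. The fallback forms the tertiary C–O bond by copper-catalysed propargylation; it sets out from 13 and comes back at 14. Phenol 13 with 3-chloro-3-methylbut-1-yne, CuCl2 (cat.) and DBU in MeCN at 0 °C should give the aryl 1,1-dimethylpropargyl ether F10. Semihydrogenation (H2, Pd on CaCO3 poisoned with Pb(OAc)2, quinoline, EtOAc) would then give 14.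

**Further compounds**

F1 | step 15 | 1-{2-hydroxy-3-(3-methylbut-2-en-1-yl)-4,6-bis(tert-butyldimethylsilyloxy)-5-[2-(tert-butyldimethylsilyloxy)ethyl]phenyl}ethanol (racemic) | CC(O)c1c(O)c(CC=C(C)C)c(O[Si](C)(C)C(C)(C)C)c(CCO[Si](C)(C)C(C)(C)C)c1O[Si](C)(C)C(C)(C)C
F2 | step 15 | 1-{2-hydroxy-3-(3-methylbut-2-en-1-yl)-4,6-bis(tert-butyldimethylsilyloxy)-5-[2-(tert-butyldimethylsilyloxy)ethyl]phenyl}ethanone | CC(=O)c1c(O)c(CC=C(C)C)c(O[Si](C)(C)C(C)(C)C)c(CCO[Si](C)(C)C(C)(C)C)c1O[Si](C)(C)C(C)(C)C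
F3 | step 15 | (E)-3-(dimethylamino)-1-{2-hydroxy-3-(3-methylbut-2-en-1-yl)-4,6-bis(tert-butyldimethylsilyloxy)-5-[2-(tert-butyldimethylsilyloxy)ethyl]phenyl}prop-2-en-1-one | CN(C)/C=C/C(=O)c1c(O)c(CC=C(C)C)c(O[Si](C)(C)C(C)(C)C)c(CCO[Si](C)(C)C(C)(C)C)c1O[Si](C)(C)C(C)(C)C
F4 | step 15 | 5,7-bis(tert-butyldimethylsilyloxy)-6-[2-(tert-butyldimethylsilyloxy)ethyl]-8-(3-methylbut-2-en-1-yl)-4H-chromen-4-one | O=c1ccoc2c(CC=C(C)C)c(O[Si](C)(C)C(C)(C)C)c(CCO[Si](C)(C)C(C)(C)C)c(O[Si](C)(C)C(C)(C)C)c12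
F5 | step 15 | (4-bromo-2-methoxyphenoxy)(tert-butyl)dimethylsilane | COc1cc(Br)ccc1O[Si](C)(C)C(C)(C)C
F6 | step 15 | [4-(tert-butyldimethylsilyloxy)-3-methoxyphenyl]boronic acid | COc1cc(B(O)O)ccc1O[Si](C)(C)C(C)(C)C
F7 | step 14 | 1-{2-{[4-(tert-butyldimethylsilyloxy)-3-methoxyphenyl]methoxy}-3-(3-methylbut-2-en-1-yl)-4,6-bis(tert-butyldimethylsilyloxy)-5-[2-(tert-butyldimethylsilyloxy)ethyl]phenyl}ethanol (racemic) | CC(O)c1c(OCc2ccc(O[Si](C)(C)C(C)(C)C)c(OC)c2)c(CC=C(C)C)c(O[Si](C)(C)C(C)(C)C)c(CCO[Si](C)(C)C(C)(C)C)c1O[Si](C)(C)C(C)(C)C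
F8 | step 14 | 1-{2-{[4-(tert-butyldimethylsilyloxy)-3-methoxyphenyl]methoxy}-3-(3-methylbut-2-en-1-yl)-4,6-bis(tert-butyldimethylsilyloxy)-5-[2-(tert-butyldimethylsilyloxy)ethyl]phenyl}ethanone | CC(=O)c1c(OCc2ccc(O[Si](C)(C)C(C)(C)C)c(OC)c2)c(CC=C(C)C)c(O[Si](C)(C)C(C)(C)C)c(CCO[Si](C)(C)C(C)(C)C)c1O[Si](C)(C)C(C)(C)C
F9 | step 14 | 4,4,4-trifluoro-1-{2-{[4-(tert-butyldimethylsilyloxy)-3-methoxyphenyl]methoxy}-3-(3-methylbut-2-en-1-yl)-4,6-bis(tert-butyldimethylsilyloxy)-5-[2-(tert-butyldimethylsilyloxy)ethyl]phenyl}butane-1,3-dione | O=C(CC(=O)C(F)(F)F)c1c(OCc2ccc(O[Si](C)(C)C(C)(C)C)c(OC)c2)c(CC=C(C)C)c(O[Si](C)(C)C(C)(C)C)c(CCO[Si](C)(C)C(C)(C)C)c1O[Si](C)(C)C(C)(C)C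
F10 | step 9 | 1,3-bis(tert-butyldimethylsilyloxy)-2-[2-(tert-butyldimethylsilyloxy)ethyl]-5-(2-methylbut-3-yn-2-yloxy)benzene | C#CC(C)(C)Oc1cc(O[Si](C)(C)C(C)(C)C)c(CCO[Si](C)(C)C(C)(C)C)c(O[Si](C)(C)C(C)(C)C)c1
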